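(The earlier runs and the new flask are calculated for an exercise, noise included.)

The number I decide by is 0.183 min⁻¹: the drain constant, a pseudo-first-order constant, is the rate at which the pool c(E) + c(J) shrinks in the east run between its first and last readings. My next flasks keep east's Q at 0.84 mM but charge E at 20 mM, and the decision is when to stop.

| setting | south-east | north-west | east | teal | ochre |
|---|---|---|---|---|---|
| E | 20 mM | 20 mM | 30 mM | 20 mM | 20 mM |
| Q | 0.42 mM | 1.7 mM | 0.84 mM | 0.84 mM | 0.84 mM |
| remark | run made earlier | run made earlier | run made earlier |  |  |
| time |  |  |  | 2.5 min | 8.0 min |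

| run | time / min | J / % | E / % |
|---|---|---|---|
| south-east | 0.250 | 69.8 | 23.4 |
| south-east | 0.500 | 74.2 | 17.3 |
| south-east | 1.33 | 66.0 | 17.3 |
| south-east | 3.00 | 57.7 | 14.0 |
| north-west | 0.250 | 73.1 | 18.3 |
| north-west | 0.500 | 67.8 | 16.8 |
| north-west | 1.33 | 54.6 | 14.9 |
| north-west | 3.00 | 37.0 | 8.5 |
| east | 0.417 | 72.9 | 18.7 |
| east | 1.00 | 65.8 | 18.1 |
| east | 2.00 | 55.9 | 13.0 |
| east | 3.00 | 46.4 | 10.7 |

(readings scatter by 1 percentage point)

- which of the two there is more of at the end, teal (J / D)
- which of the two there is more of at the end, ochre (J / D)
- amount of J at the end, in percent of the E charged, teal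
- amount of J at the end, in percent of the E charged, ochre

- the numbers in the tables scatter by 1 percentage point (one standard deviation)
- candidate steps: 2 Q <-> G; E + Q <-> Q + J; Q + L -> Q + D; E <-> L

The same reading gives 0.0954 min⁻¹ in the south-east run and 0.254 min⁻¹ in the north-west run. North-west has 4.05 times the Q of south-east but a constant only 2.66 times as large, so the Q charge must be held when the constant is carried over. East's value lies above the first and below the second, although east started with more E, so I treat the drain as first-order in the pool and take it to 20 mM.

Running east's last readings on with this constant, my own reckoning for teal gives J 50.8% and puts about 37.4% outside the pool, as L and D. For ochre it gives J 18.6% and about 77.1% outside the pool. So I stop at 2.5 min if I want J, and leaving the flask to 8.0 min serves D.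

The forecast names J for teal and D for ochre, with a slightly different pair of figures: J 50.5% (47% to 54%) in teal and 19.5% (14% to 26%) in ochre. Its ground is that “the east rate should carry over to 20 mM E”.

Teal gives J 52.2% against D 34.7%, and ochre gives J 22.0% against D 72.5%.

    2 Q ⇌ G, settled at all times (K = 540 L mol⁻¹)
    E + Q ⇌ Q + J (K = 3.90, k = 480 L mol⁻¹ s⁻¹)
    Q + L → Q + D (k = 1100 L mol⁻¹ s⁻¹)
    E ⇌ L (K = 0.0240, k = 0.250 s⁻¹)

Ochre holds 30 percentage points less J than teal, and the main reason is the difference in time: ochre without that difference stands at 52.2% of J, not 22.0%. Starting from teal's J, 0.183 min⁻¹ gives 19.1% for ochre against the 22.0% found, and 62.7% for a reading of teal at 1.5 min against the 61.1% that reading gives.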